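**Retrosynthetic overview**

1. Prostanoid numbering is used (C1 ester carbon, ring C8–C12, C9 ketone, C10–Br, C12 carbinol). The last disconnection is C7=C8, by Horner–Wadsworth–Emmons olefination of a ring phosphonate (C8–C20) with the E enal C1–C7, itself made by cross-metathesis.
2. The key disconnection is C8–C12. The enabling feature is the 4-hydroxycyclopent-2-enone: carbinol C12 and ketone C9 stand in a 1,4-relation across C10=C11, with C8 next to C9. This is the retron of a 2-furylcarbinol (furan O → C9=O, furan C3–Br → C10–Br, furan C5 → C12, carbinol carbon → C8).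
3. The key step opens the furan with acid and water to a 1,4-dihydroxypentadienyl cation, which closes by conrotatory 4π electrocyclisation. This copies the oxidopentadienyl-cation closure of the presumed allene-oxide biosynthesis of marine prostanoids; a chiral Brønsted acid is meant to funnel the racemic carbinol into the 12R series.
4. Two temporary elements are removed again: the furan ring (opened in the key step) and the phosphonate on C8 (it activates C8–H, carries the olefination and leaves as phosphate).
5. Ring order: the furan ring is purchased; the cyclopentenone C8–C12, the only ring of the target, is the only and last ring closure. The furan precursor comes from furan by allylation, bromination, halogen dance/formylation and Pudovik addition.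

Key step: step 6

Remark on the chemistry: the sense of induction of the chiral acid in step 6 cannot be predicted with certainty; the first experiment would show which enantiomer of the acid gives the 12R series.

**Route**

Step 1
Reactants: 1 (2Z)-oct-2-en-1-ol
Product: 2 (2Z)-1-bromooct-2-ene
Conditions: CBr4, PPh3, CH2Cl2, 0 °C
Reagents that add atoms: carbon tetrabromide, BrC(Br)(Br)Br
Why: Appel reaction, in which bromide displaces the alkoxyphosphonium group at the primary allylic carbon in an SN2 fashion at 0 °C, so the Z alkene should be kept and no stereocentre is formed.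

Step 2
Reactants: 3 furan; 2 (2Z)-1-bromooct-2-ene
Product: 5 2-[(2Z)-oct-2-en-1-yl]furan, via 2-furyllithium 4 (not isolated)
Conditions: n-BuLi, THF, −78 → 0 °C; then 2, −78 °C → rt
Reagents that add atoms: none
Why: α-Lithiation of furan followed by SN2 alkylation of the furyllithium with the primary allylic bromide, a reliable entry to 2-allylfurans that leaves the Z alkene untouched and forms no stereocentre.

Step 3
Reactants: 5 2-[(2Z)-oct-2-en-1-yl]furan
Product: 6 2-bromo-5-[(2Z)-oct-2-en-1-yl]furan
Conditions: NBS, DMF, −20 → 0 °C, dark
Reagents that add atoms: N-bromosuccinimide, O=C1CCC(=O)N1Br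
Why: Electrophilic aromatic bromination of the 2-alkylfuran at its free α-position, which in DMF at low temperature in the dark should be much faster than ionic or radical attack on the isolated alkene.

Step 4
Reactants: 6 2-bromo-5-[(2Z)-oct-2-en-1-yl]furan
Product: 9 3-bromo-5-[(2Z)-oct-2-en-1-yl]furan-2-carbaldehyde, via 2-bromo-3-lithiofuran 7 (not isolated), via 3-bromo-2-lithiofuran 8 (not isolated)
Conditions: LiN(iPr)2, THF, −78 °C, 1 h; then DMF, −78 → 0 °C; H2O
Reagents that add atoms: N,N-dimethylformamide, CN(C)C=O
Why: Base-induced halogen dance, in which deprotonation ortho to bromine gives 7, a bromine–lithium exchange relay moves bromine to C3 and lithium to the more stable α-position (8), and formylation with DMF then fixes the 2,3,5-pattern that later places bromine on C10.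

Step 5
Reactants: 9 3-bromo-5-[(2Z)-oct-2-en-1-yl]furan-2-carbaldehyde; 10 diethyl phosphite
Product: 11 racemic diethyl {[3-bromo-5-[(2Z)-oct-2-en-1-yl]furan-2-yl](hydroxy)methyl}phosphonate
Conditions: Et3N (20 mol%), CH2Cl2, rt
Reagents that add atoms: none
Why: Pudovik reaction (amine-catalysed addition of the H-phosphonate to the aldehyde), whose new carbinol centre is left racemic on purpose because step 6 erases it, and which forms no co-product.

Step 6
Reactants: 11 racemic diethyl {[3-bromo-5-[(2Z)-oct-2-en-1-yl]furan-2-yl](hydroxy)methyl}phosphonate
Product: 14 diethyl [(2R)-4-bromo-2-hydroxy-2-[(2Z)-oct-2-en-1-yl]-5-oxocyclopent-3-en-1-yl]phosphonate, via furfuryl cation 12 (not isolated), via dihydroxypentadienyl cation 13 (not isolated)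
Conditions: 3,3′-bis(2,4,6-triisopropylphenyl)-BINOL N-triflylphosphoramide (10 mol%, enantiomer chosen for the 12R series), H2O (5 equiv), CHCl3, 40 °C
Reagents that add atoms: water, O
Why: Proposed new method: the chiral acid should ionise both enantiomers of 11 to the same furfuryl cation 12, water should add at the alkyl-bearing furan carbon (the later C12) and the resulting hemiketal should open to the 1,4-dihydroxypentadienyl cation 13, which forms the C8–C12 bond and, after loss of a proton from the C9 oxygen, the 2-bromo-4-hydroxycyclopent-2-enone. The closest known reaction types are the racemic Lewis acid-catalysed Piancatelli rearrangement of 5-alkyl-2-furylcarbinols and of furyl(hydroxy)methylphosphonates, the chiral phosphoric acid-catalysed aza-Piancatelli rearrangement and the chiral N-triflylphosphoramide-catalysed Nazarov cyclisation, so that only the enantioselective variant with water as nucleophile on this phosphonate class is new. The cyclopentenone ring closes by a thermally allowed conrotatory 4π electrocyclisation of 13 (in Baldwin terms a 5-(enolendo)-exo-trig bond formation that the pericyclic pathway makes easy), the same mode of closure as that of the oxidopentadienyl cation in the presumed allene-oxide biosynthesis of the marine prostanoids. The C12 carbinol centre is set by the sense of conrotation, which the chiral phosphoramide anion, held on 13 by hydrogen bonds to its two hydroxyl groups and the P=O group, is expected to dictate, and because the carbinol centre of 11 is erased in 12 the step is enantioconvergent. The centre at the phosphorus-bearing carbon C8 needs no control, since its epimers are both used in step 8 where C8 becomes an alkene carbon. The step needs attack of water at furan C5 and not at the carbinol carbon, which is secured because the latter attack only returns 11 while the 5-alkyl group stabilises the oxocarbenium ion, and it needs the skipped Z alkene and the C–Br bond to survive, which a mild acid of low nucleophilicity at 40 °C should allow without any co-product being formed.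

Step 7
Reactants: 15 methyl hex-5-enoate; 16 (2E)-but-2-enal
Product: 17 methyl (5E)-7-oxohept-5-enoate
Conditions: second-generation Grubbs catalyst RuCl2(=CHPh)(PCy3)(SIMes) (2 mol%), 16 in excess, CH2Cl2, 40 °C
Reagents that add atoms: none
Why: Olefin cross-metathesis of a terminal alkene with an excess of the electron-poor crotonaldehyde, which should give the E enal selectively with loss of propene.

Step 8
Reactants: 14 diethyl [(2R)-4-bromo-2-hydroxy-2-[(2Z)-oct-2-en-1-yl]-5-oxocyclopent-3-en-1-yl]phosphonate; 17 methyl (5E)-7-oxohept-5-enoate
Product: 18 methyl (5E,7E,12R,14Z)-10-bromo-12-hydroxy-9-oxoprosta-5,7,10,14-tetraenoate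
Conditions: LiCl, iPr2NEt, MeCN, 0 °C
Reagents that add atoms: none
Why: Horner–Wadsworth–Emmons olefination of the cyclic β-ketophosphonate under LiCl/amine conditions, in which only the acidic C8–H is ionised so that the C12 hydroxyl stays protonated and cannot be eliminated (the product would be a cyclopentadienone); both C8 epimers give the same anion, the E alkylidene with C6 anti to the C9 carbonyl is the expected major isomer, and the C5=C6 E alkene and the C12 centre are carried through unchanged.

**Compound list**

1 | (2Z)-oct-2-en-1-ol | CCCCC/C=C\CO | starting material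
2 | (2Z)-1-bromooct-2-ene | CCCCC/C=C\CBr | intermediate
3 | furan | c1ccoc1 | starting material
4 | 2-furyllithium (formed in the flask, not isolated) | [Li]c1ccco1 | intermediate
5 | 2-[(2Z)-oct-2-en-1-yl]furan | CCCCC/C=C\Cc1ccco1 | intermediate
6 | 2-bromo-5-[(2Z)-oct-2-en-1-yl]furan | CCCCC/C=C\Cc1ccc(Br)o1 | intermediate
7 | 2-bromo-3-lithio-5-[(2Z)-oct-2-en-1-yl]furan (formed in the flask, not isolated) | CCCCC/C=C\Cc1cc([Li])c(Br)o1 | intermediate
8 | 3-bromo-2-lithio-5-[(2Z)-oct-2-en-1-yl]furan (formed in the flask, not isolated) | CCCCC/C=C\Cc1cc(Br)c([Li])o1 | intermediate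
9 | 3-bromo-5-[(2Z)-oct-2-en-1-yl]furan-2-carbaldehyde | CCCCC/C=C\Cc1cc(Br)c(C=O)o1 | intermediate
10 | diethyl phosphite (diethyl H-phosphonate) | CCO[PH](=O)OCC | starting material
11 | racemic diethyl {[3-bromo-5-[(2Z)-oct-2-en-1-yl]furan-2-yl](hydroxy)methyl}phosphonate | CCCCC/C=C\Cc1cc(Br)c(o1)C(O)P(=O)(OCC)OCC | intermediate
12 | furfuryl cation: 3-bromo-2-[(diethoxyphosphoryl)methylidene]-5-[(2Z)-oct-2-en-1-yl]-2H-furan-1-ium (formed in the flask, not isolated) | CCCCC/C=C\CC1=[O+]C(=CP(=O)(OCC)OCC)C(Br)=C1 | intermediate
13 | 1,4-dihydroxypentadienyl cation: O-protonated open-chain enol ketone P–C8H=C9(OH)–C10(Br)=C11H–C12(=OH+)–octenyl, C9 and C12 cis on C10=C11 (formed in the flask, not isolated) | CCCCC/C=C\CC(=[OH+])/C=C(Br)\C(O)=CP(=O)(OCC)OCC | intermediate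
14 | diethyl [(2R)-4-bromo-2-hydroxy-2-[(2Z)-oct-2-en-1-yl]-5-oxocyclopent-3-en-1-yl]phosphonate (12R in prostanoid numbering; both epimers at the phosphorus-bearing carbon C1, which are used together) | CCCCC/C=C\C[C@@]1(O)C=C(Br)C(=O)C1P(=O)(OCC)OCC | intermediate
15 | methyl hex-5-enoate | COC(=O)CCCC=C | starting material
16 | (2E)-but-2-enal (crotonaldehyde) | C/C=C/C=O | starting material
17 | methyl (5E)-7-oxohept-5-enoate | COC(=O)CCC/C=C/C=O | intermediate
18 | methyl (5E,7E,12R,14Z)-10-bromo-12-hydroxy-9-oxoprosta-5,7,10,14-tetraenoate | CCCCC/C=C\C[C@@]1(O)C=C(Br)C(=O)/C1=C/C=C/CCCC(=O)OC | target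

**Step count and risks**

Total step count: 8. Longest linear sequence: 7 steps (steps 1 to 6 and step 8); step 7 is a one-step side branch.

Steps most likely to fail:

1. Step 6 (proposed new method). Ionisation of the carbinol, which is deactivated by the phosphoryl group and the bromine, may be too slow with the chiral acid. The chiral anion may also fail to control the sense of conrotation, and acid-promoted migration of the C14=C15 alkene into conjugation could erode material. The fallback uses known chemistry and gives up catalyst control for a racemic synthesis with resolution. It sets out from 11, which is rearranged under established Lewis acid conditions (Dy(OTf)3, t-BuOH/H2O, 80 °C) to racemic diethyl [4-bromo-2-hydroxy-2-[(2Z)-oct-2-en-1-yl]-5-oxocyclopent-3-en-1-yl]phosphonate F1. F1 is olefinated with 17 as in step 8 to racemic methyl (5E,7E,14Z)-10-bromo-12-hydroxy-9-oxoprosta-5,7,10,14-tetraenoate F2, whose only stereocentre is C12. Its enantiomers are separated by preparative chromatography on a chiral stationary phase (amylose tris(3,5-dimethylphenylcarbamate)), and the route comes back at 18.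

2. Step 8. Enantiopurity may erode through base-induced retro-aldol opening of the C8–C12 bond (the C12 alkoxide expelling the stabilised phosphonate carbanion) and re-closure before the olefination. E selectivity at C7=C8 may also be incomplete. The fallback masks the alkoxide donor. It sets out from 14, which is silylated with N-(trimethylsilyl)imidazole in CH2Cl2 to diethyl [(2R)-4-bromo-2-[(2Z)-oct-2-en-1-yl]-5-oxo-2-(trimethylsilyloxy)cyclopent-3-en-1-yl]phosphonate F3. Olefination of F3 with 17 (LiCl, DBU, MeCN) should give methyl (5E,7E,12R,14Z)-10-bromo-9-oxo-12-(trimethylsilyloxy)prosta-5,7,10,14-tetraenoate F4. Cleavage of the silyl ether with HF·pyridine in THF at 0 °C comes back at 18.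

3. Step 4. The bromine migration may stop short of completion, and the amide base may instead deprotonate the doubly activated furfuryl–allyl CH2, with loss of the skipped Z alkene. The fallback builds the substitution pattern without an amide base next to the side chain. It sets out from 2 and commercial 2,3-dibromofuran. The dibromofuran is deprotonated at C5 (LiN(iPr)2, THF, −78 °C) and alkylated with 2 to 2,3-dibromo-5-[(2Z)-oct-2-en-1-yl]furan F5. Selective bromine–lithium exchange at the α-bromine (n-BuLi, Et2O, −78 °C) gives the same lithiofuran 8, and quenching with DMF comes back at 9.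

Further compounds
F1 | step 6 | racemic diethyl [4-bromo-2-hydroxy-2-[(2Z)-oct-2-en-1-yl]-5-oxocyclopent-3-en-1-yl]phosphonate | CCCCC/C=C\CC1(O)C=C(Br)C(=O)C1P(=O)(OCC)OCC
F2 | step 6 | racemic methyl (5E,7E,14Z)-10-bromo-12-hydroxy-9-oxoprosta-5,7,10,14-tetraenoate | CCCCC/C=C\CC1(O)C=C(Br)C(=O)/C1=C/C=C/CCCC(=O)OC
F3 | step 8 | diethyl [(2R)-4-bromo-2-[(2Z)-oct-2-en-1-yl]-5-oxo-2-(trimethylsilyloxy)cyclopent-3-en-1-yl]phosphonate | CCCCC/C=C\C[C@@]1(O[Si](C)(C)C)C=C(Br)C(=O)C1P(=O)(OCC)OCC
F4 | step 8 | methyl (5E,7E,12R,14Z)-10-bromo-9-oxo-12-(trimethylsilyloxy)prosta-5,7,10,14-tetraenoate | CCCCC/C=C\C[C@@]1(O[Si](C)(C)C)C=C(Br)C(=O)/C1=C/C=C/CCCC(=O)OC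
F5 | step 4 | 2,3-dibromo-5-[(2Z)-oct-2-en-1-yl]furan | CCCCC/C=C\Cc1cc(Br)c(Br)o1
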